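**Retrosynthetic overview**
1. Target 7 is the tyrosol ester of an unbranched C25 acid. The C11–C12 bond of the acyl chain is cut into two primary alkyl radicals, each traced back to a carboxylic acid: tetradecyl from pentadecanoic acid (C15 minus CO2), and the ester-bearing undecyl radical from the tyrosol half ester of dodecanedioic acid (C12 minus CO2).
2. Both acids are activated as N-acyloxyphthalimides and joined, like polarity with like polarity, by a nickel-electrocatalytic doubly decarboxylative cross-coupling. This is a reductive Kolbe-type union, run as the last step without protecting groups.
3. Enabling feature: C2–C25 of the acyl chain form an unbranched, heteroatom-free polymethylene, so C11 and C12 are both unhindered CH2 carbons that give well-behaved primary radicals. The ester C1(=O)–O and the 4-hydroxyphenyl ring lie ten or more bonds from C11. They are inert to reduction, but the phenol ring is labile to oxidation, so the radicals are generated at the cathode and not at the anode.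
4. The second disconnection is the ester C1–O bond. It is made first, by lipase acylation of only the aliphatic OH of tyrosol with excess symmetrical diacid.
5. No ring is formed: the benzene ring arrives intact with tyrosol, and there is no stereocentre to set.

Key step: step 4

Assumption: 7 has no stereocentre and no stereogenic double bond. It is achiral and exists as one species, so no stereocontrol is needed.

**Step 1**
Reactants: 1 tyrosol [4-(2-hydroxyethyl)phenol]; 2 dodecanedioic acid
Product: 3 12-[2-(4-hydroxyphenyl)ethoxy]-12-oxododecanoic acid (tyrosol half ester of 2, phenol free)
Conditions: 2 (4 equiv), immobilised Candida antarctica lipase B, 4 Å MS, 2-methyl-2-butanol, 55 °C; filter, crystallise out and recycle excess 2, SiO2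
Reagents that add atoms: none
Why: In this lipase-catalysed esterification the acyl-enzyme is intercepted only by the primary aliphatic OH of 1 because the phenolic OH is not a substrate, the fourfold excess of the symmetrical diacid keeps a second esterification statistically minor, and the sieves remove the water.

**Step 2**
Reactants: 3 12-[2-(4-hydroxyphenyl)ethoxy]-12-oxododecanoic acid
Product: 4 1-(1,3-dioxoisoindolin-2-yl) 12-[2-(4-hydroxyphenyl)ethyl] dodecanedioate (redox-active ester of 3)
Conditions: N-hydroxyphthalimide (1.05 equiv), DIC (1.05 equiv), THF, 0 °C to rt, no DMAP; filter, short SiO2 plug, use promptly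
Reagents that add atoms: N-hydroxyphthalimide, O=C1c2ccccc2C(=O)N1O
Why: In this carbodiimide active-ester formation the acidic, alpha-effect N–OH nucleophile should outcompete the neutral phenol for the O-acylisourea when no acyl-transfer catalyst is present, which is the same selectivity that allows the shelf-stable N-hydroxysuccinimide ester of 3-(4-hydroxyphenyl)propanoic acid to be made with its phenol free.

**Step 3**
Reactants: 5 pentadecanoic acid
Product: 6 1,3-dioxoisoindolin-2-yl pentadecanoate (redox-active ester of 5)
Conditions: N-hydroxyphthalimide (1.0 equiv), DIC (1.1 equiv), DMAP (5 mol %), CH2Cl2, rt; filter, recrystallise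
Reagents that add atoms: N-hydroxyphthalimide, O=C1c2ccccc2C(=O)N1O
Why: This is a standard Steglich-type carbodiimide esterification of an unfunctionalised fatty acid with N-hydroxyphthalimide, and no competing group is present.

**Step 4**
Reactants: 4 1-(1,3-dioxoisoindolin-2-yl) 12-[2-(4-hydroxyphenyl)ethyl] dodecanedioate; 6 1,3-dioxoisoindolin-2-yl pentadecanoate
Product: 7 2-(4-hydroxyphenyl)ethyl pentacosanoate
Conditions: 4 (1 equiv), 6 (3 equiv), NiCl2·glyme (20 mol %), 4,4',4''-tri-tert-butyl-2,2':6',2''-terpyridine (20 mol %), NaI, DMF/THF, undivided cell, Zn(+)/RVC(−), constant current until both esters are consumed (at least 1 F per mol of redox-active ester), rt, Ar; dilute HCl work-up, SiO2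
Reagents that add atoms: none
Why: Low-valent (terpyridine)nickel generated at the cathode transfers one electron to each N-acyloxyphthalimide, whose radical anion breaks at N–O and loses CO2, so that 6 gives the tetradecyl radical and 4 the 11-[2-(4-hydroxyphenyl)ethoxy]-11-oxoundecyl radical; successive capture of the two primary radicals at nickel and reductive elimination from the dialkylnickel(III) species form the C11–C12 bond. The closest known reaction type is the nickel-electrocatalytic doubly decarboxylative C(sp3)–C(sp3) cross-coupling of two redox-active esters, the reductive counterpart of a mixed Kolbe electrolysis, which is established for primary–primary pairs including partners derived from diacid half esters. No ring is closed and no stereocentre is created. The step needs cross-coupling over homo-coupling, and since the two radicals are sterically and electronically alike the outcome is statistical: a threefold excess of the cheap ester 6 should channel most of 4 into 7, and the two homodimers (octacosane, a hydrocarbon, and the bis-tyrosol ester of docosanedioic acid, a diphenol) lie far to either side of the monophenol 7 in polarity and should separate on silica. The step also needs the 4-hydroxyphenyl ring and the alkyl ester to stay untouched, which is secured by generating the radicals reductively: the sacrificial zinc anode is oxidised far below the potential of a phenol (which an anodic Kolbe coupling would destroy), and neither the ester nor the arene is reducible at the working potential of the nickel catalyst. Hydrogen bonding of the phenolic O–H to DMF should slow H-atom and proton transfer to the radicals and alkylnickel species relative to capture at nickel, Zn2+ ties up the phthalimide anion so that no phenoxide forms to attack the active esters, and the ten-carbon spacer leaves the radical centre no activated C–H or π-bond within reach for 1,5-transfer or cyclisation.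

**Compound list**
1 | tyrosol, 4-(2-hydroxyethyl)phenol | OCCc1ccc(O)cc1 | starting material
2 | dodecanedioic acid | OC(=O)CCCCCCCCCCC(=O)O | starting material
3 | 12-[2-(4-hydroxyphenyl)ethoxy]-12-oxododecanoic acid | OC(=O)CCCCCCCCCCC(=O)OCCc1ccc(O)cc1 | intermediate
4 | 1-(1,3-dioxoisoindolin-2-yl) 12-[2-(4-hydroxyphenyl)ethyl] dodecanedioate | O=C(CCCCCCCCCCC(=O)OCCc1ccc(O)cc1)ON1C(=O)c2ccccc2C1=O | intermediate
5 | pentadecanoic acid | CCCCCCCCCCCCCCC(=O)O | starting material
6 | 1,3-dioxoisoindolin-2-yl pentadecanoate | CCCCCCCCCCCCCCC(=O)ON1C(=O)c2ccccc2C1=O | intermediate
7 | 2-(4-hydroxyphenyl)ethyl pentacosanoate | CCCCCCCCCCCCCCCCCCCCCCCCC(=O)OCCc1ccc(O)cc1 | target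

**Step count**
Total steps: 4. Longest linear sequence: 3 (steps 1, 2, 4).

**Steps most likely to fail**

Step 4. The risks are three. Statistical radical pairing may divert too much material into homo-coupling. The ester-bearing radical or its alkylnickel species may be reduced prematurely through proton or H-atom transfer from the phenolic O–H. The waxy products may passivate the cathode.

The fallback makes the same C11–C12 bond as a polar nucleophile/electrophile union with the phenol masked. It sets out from 1 and comes back at 7.
- Lipase-catalysed esterification of 1 with commercial 11-bromoundecanoic acid should give 2-(4-hydroxyphenyl)ethyl 11-bromoundecanoate F1.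
- TBSCl/imidazole in DMF should give 2-{4-[(tert-butyldimethylsilyl)oxy]phenyl}ethyl 11-bromoundecanoate F2.
- Li2CuCl4-catalysed Grignard–alkyl bromide coupling with commercial tetradecylmagnesium chloride (THF/NMP, −20 to 0 °C, conditions under which alkyl esters are tolerated) should give 2-{4-[(tert-butyldimethylsilyl)oxy]phenyl}ethyl pentacosanoate F3.
- TBAF buffered with AcOH (THF, 0 °C) releases the phenol to give 7.

Step 1. The risks are over-esterification at the second carboxyl group, sluggish conversion because the diacid dissolves poorly, and a laborious separation from the excess diacid.

The fallback replaces statistical differentiation by a diacid that is already desymmetrised. It sets out from 1 and comes back at 3.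
- Mitsunobu esterification (PPh3, DIAD, THF, 0 °C) of 1 with commercial 12-(tert-butoxy)-12-oxododecanoic acid activates only the aliphatic alcohol, and the more acidic carboxylic acid acts as the nucleophile in preference to the phenol. It should give 1-tert-butyl 12-[2-(4-hydroxyphenyl)ethyl] dodecanedioate F4.
- TFA/CH2Cl2 (0 °C to rt) cleaves the tert-butyl ester to give 3.

Step 2. The risks are competing acylation of the phenolic oxygen by the carbodiimide-activated acid, which would lead to oligomerisation, and slow self-acylation on standing.

The fallback reverses the order of events so that an activated acyl group is never generated in the presence of the phenol. It sets out from 2 and comes back at 4.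
- Excess 2 with N-hydroxyphthalimide (limiting) and DIC in THF should give 12-[(1,3-dioxoisoindolin-2-yl)oxy]-12-oxododecanoic acid F5.
- The remaining free acid of F5 is joined to the aliphatic OH of 1 by Mitsunobu esterification (PPh3, DIAD, THF, 0 °C, in the dark) to give 4.

**Further compounds**
F1 | step 4 | 2-(4-hydroxyphenyl)ethyl 11-bromoundecanoate | BrCCCCCCCCCCC(=O)OCCc1ccc(O)cc1
F2 | step 4 | 2-{4-[(tert-butyldimethylsilyl)oxy]phenyl}ethyl 11-bromoundecanoate | BrCCCCCCCCCCC(=O)OCCc1ccc(O[Si](C)(C)C(C)(C)C)cc1
F3 | step 4 | 2-{4-[(tert-butyldimethylsilyl)oxy]phenyl}ethyl pentacosanoate | CCCCCCCCCCCCCCCCCCCCCCCCC(=O)OCCc1ccc(O[Si](C)(C)C(C)(C)C)cc1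
F4 | step 1 | 1-tert-butyl 12-[2-(4-hydroxyphenyl)ethyl] dodecanedioate | CC(C)(C)OC(=O)CCCCCCCCCCC(=O)OCCc1ccc(O)cc1
F5 | step 2 | 12-[(1,3-dioxoisoindolin-2-yl)oxy]-12-oxododecanoic acid | OC(=O)CCCCCCCCCCC(=O)ON1C(=O)c2ccccc2C1=O
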